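Slowness is what we reckon with: in Tuesday's, at the charged concentrations, the second step has a half-life for J of 0.61 min, slower than the 0.21 min of the first step's forward rate on Z.

    Z + E ⇌ J + G (K1 = 1.01, k1 = 0.210 L mol⁻¹ s⁻¹)
    E + J → E.J (k2 = 0.0717 L mol⁻¹ s⁻¹)

| setting | Tuesday's | Friday's | Thursday's | Monday's |
|---|---|---|---|---|
| Z | 0.26 M | 0.26 M (fed, over 80 s) | 0.26 M | 0.26 M (fed, over 20 s) |
| E | 0.265 M | 0.265 M | 0.265 M (fed, over 80 s) | 0.265 M |
| time | 3.0 min | 3.0 min | 3.0 min | 3.0 min |
| remark | everything together at the start | all else is in the flask from the start; the feed brings no volume worth counting | all else is in the flask from the start; the feed brings no volume worth counting | all else is in the flask from the start; the feed brings no volume worth counting |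

1. the best flask by share of J in J plus E.J; "all alike" if 1.5 percentage points covers them all (Tuesday's / Friday's / Thursday's / Monday's / all alike)
2. share of J in J plus E.J at the end, Tuesday's
3. share of J in J plus E.J at the end, Friday's
4. share of J in J plus E.J at the end, Thursday's
5. share of J in J plus E.J at the end, Monday's

We take the symmetric case as our zero. The constant K1 is close to one, and the charges differ by 0.00500 M. So, before any loss, the first step balances near half conversion, with Z, E, J and G about equal at that point. The second step removes one E with each J, so c(E) and c(J) fall together and the quotient of the balance stays put. Then c(J) obeys a plain second-order loss.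

c₀ = cA/2 = 0.130 M

τ = 1/(k2 c₀) = 1.79 min

share of J = 1/(1 + T/τ)

We call τ the loss time: the exposure T at which this share, the selectivity to J, has fallen to half. Two extremes can be solved in the head.

Balance from the first moment, T = t1: 37.4%

Loss waits for the end of the slow feed, T = t1 − tf: 51.8%

Loss waits for the end of the quick feed, T = t1 − tq: 40.1%

Tuesday's sits near the first line, since 0.21 min is short against 3.0 min. Monday's lies between the first and third lines. Friday's and Thursday's lie between the first two. We place Thursday's toward the upper line and Friday's below it: Friday's gets its 0.265 M of E at the start, and Thursday's gets it over 80 s.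

The forecast gave 37.3% for Tuesday's, 41.2% for Friday's, 45.5% for Thursday's and 38.2% for Monday's, with Thursday's best, and spoke of “slow second-order loss of J to E”.

The flasks give 37.3% for Tuesday's, 41.5% for Friday's, 45.4% for Thursday's and 38.5% for Monday's, and Thursday's is best.

In Thursday's at 0.685 min, J falls back 2.9 times faster than it goes on. At 3.00 min Thursday's holds Z at 49.3% of its charge, and J at 23.0%. Read on τ, Thursday's share is an exposure of 2.15 min out of 3.0 min. Adding the further 2.00 min gives 30.1%, and Thursday's left until 5.0 min reads 29.8%.

The numbers belong to no real substance.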